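The numbers in the tables are simulated for substances that don't exist, and the scatter is random.

**Amounts first.** I count the second nucleophile as a fraction of the substrate charge: grey holds 0.829, green 1.31, and this flask 0.600, less than grey. Substrate and first nucleophile stand at the same charge in grey, green and this flask.

in all of them: substrate 0.35 M; first nucleophile 0.385 M
- grey: second nucleophile 0.29 M; run made earlier
- green: second nucleophile 0.46 M; run made earlier
- flask: second nucleophile 0.210 M; time 5.0 min

| run | time / min | target / % |
|---|---|---|
| grey | 0.833 | 1.4 |
| grey | 2.00 | 2.8 |
| grey | 4.00 | 6.6 |
| grey | 6.00 | 6.9 |
| green | 1.50 | 2.5 |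
| green | 3.00 | 3.7 |
| green | 5.00 | 4.4 |
| green | 6.00 | 5.5 |

(standard deviation of a reading: 0.5 percentage points)

- the numbers in the tables scatter with a standard deviation of 0.5 percentage points
- a reading or a percentage of target counts all its forms, free or not

- amount of target in percent of the substrate charged, at 30 s, 1.5 min, 3.0 min and 5.0 min

**Turned round.** For this flask to make no more target than grey, adding second nucleophile has to cost no target between grey and green. Grey, midway between its readings at 4.00 min and 6.00 min, reads 6.75%, and green reads 4.4% at 5.00 min. That gap of 2.4 percentage points is 3.84 times the scatter of such a difference, so I take it as real.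

**The penalty.** As a reading, with its scatter, the gap gives 0.717, the penalty: the fraction of the grey target lost at 5.00 min, substrate and first nucleophile charges held, per substrate charge of second nucleophile added. I keep the grey figure as the large term and reckon only the correction. This flask lies 0.229 of a charge below grey, which adds 1.1 points, so my own figure at 5.0 min is 7.86%.

**The forecast.** It prints 0.8%, 2.3%, 4.4% and 6.5%, on the ground that “the second nucleophile does not drive formation but instead consumes the target”. Its last value is lower than mine, so the two reckonings differ there.

**The result.** The flask gives 1.35%, 3.59%, 6.16% and 8.60%, and the forecast stands within its margin.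

    substrate + target → side product (k = 0.0100 M⁻¹ s⁻¹)
    second nucleophile + intermediate → other capture product (k = 76.0 M⁻¹ s⁻¹)
    substrate → intermediate (k = 0.00200 s⁻¹)
    first nucleophile → decomposition product (k = 5.60 × 10⁻⁶ s⁻¹)
    intermediate → solvolysis product (k = 2.40 s⁻¹)
    first nucleophile + intermediate → target (k = 15.0 M⁻¹ s⁻¹)
    crystals ⇌ target, rate k7*(cs7 - [target]) while solid is left; crystals form when [target] > cs7 (solubility = 0.120 M, k = 0.260 s⁻¹)

**Penalty reused.** At 5.00 min this flask also holds 26.9% of other capture product. Carried from this flask to the grey charge, the penalty turns 8.60% into 7.19%, against the grey midpoint of 6.75%. Carried from the grey reading of 6.9% at 6.00 min to the green charge, it gives 4.52%; the green reading at 6.00 min, which the penalty was not made from, is 5.5%.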